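The stirred flask of Monday's, where target decays while substrate is still being dosed, is the vessel I reckoned by hand; the others stand beside it.

the same everywhere: enzyme 3.1 µM
- Sunday's: substrate 0.10 M; one stirred flow tank at steady state, fed with the mixture as stated, mean residence time 1.0 h
- Wednesday's: substrate 0.10 M; a closed flask charged with all of it at once and left for 1.0 h; time 1.0 h
- Monday's: substrate 0.10 M (fed, over 0.800 h); a stirred flask in which substrate is dosed at a steady rate over 0.800 h without added volume, worked up at 1.0 h; time 1.0 h
- Thursday's: substrate 0.10 M; a single well-mixed tank run continuously and read at steady state, 3.00 h in it on average

    target → over-reaction product (k1 = 0.00532 min⁻¹)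
    substrate + enzyme → target + enzyme, rate k2*[substrate]^3*[enzyme]/(1 + ([substrate]/Kh2)^3) (Kh2 = 33.1 mM, k2 = 7.92 × 10⁶ L³ mol⁻³ s⁻¹)

- order of the set-ups by the amount of target at the outlet or at the end, in percent of the substrate put in, highest first (Sunday's / Wednesday's / Monday's / Thursday's)
- amount of target at the outlet or at the end, in percent of the substrate put in, Sunday's
- amount of target at the outlet or at the end, in percent of the substrate put in, Wednesday's
- amount of target at the outlet or at the end, in percent of the substrate put in, Monday's
- amount of target at the outlet or at the end, in percent of the substrate put in, Thursday's

- the stated concentrations are those of everything mixed, before any reaction; amounts are the same in each set-up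
- the feed brings no volume worth counting
- run time (Wednesday's): 1.0 h

In Monday's flask substrate entered at 0.125 M h⁻¹, far below the ceiling of the rate law, 3.21 M h⁻¹, so I dropped the brake. Setting the cubic rate equal to the feed gave a quasi-steady hold-up of 11.2 mM substrate. Each portion therefore waited on average 0.0898 h, short beside the dosing time of 0.800 h. Portions arrive on average at the middle of the feed, so I reckoned that at 1.0 h the target had stood on average for 0.510 h, which I call the mean age of the target: the average time its molecules have been exposed to step 1 at the reading.

I then reckoned the surviving share of target in two ways. Replacing the spread of ages by this mean gave 85.0 %. Keeping the spread, with ages running evenly across a window as wide as the dosing time, and averaging the exponential decay over it gave 85.2 %. The two parted by 0.20 percentage points, so the mean did not cheat; this tests the averaging, not the wait, which both ways share. For the time after the feed stopped, the cubic law gave me a hold-up of 4.81 mM at 1.0 h, and my figure for Monday's became 80.9 %.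

The forecast ranked Monday's > Wednesday's > Sunday's > Thursday's, with Monday's at 80.6 % (range 78 % to 83 %), Wednesday's at 71.9 %, Sunday's at 68.1 % and Thursday's at 47.5 %, on the ground that “Dosing makes the target later and so gives it less time to decay”.

The simulation gives Monday's > Wednesday's > Sunday's > Thursday's, at 80.6 % for Monday's, 71.8 % for Wednesday's, 68.1 % for Sunday's and 47.5 % for Thursday's. Monday's flask held 4.8 % of its substrate at 1.00 h, against my 4.81 %. Setting the target against what had reacted and using the constant of step 1, 0.00532 min⁻¹, gives a mean age read from Monday's flask of 0.522 h, against my 0.510 h.

On a neighbour like Monday's but charged with 0.040 M substrate, the same steps gave a wait of 0.165 h, a mean age of 0.435 h and a figure of 77.3 %. The simulation gives that flask 76.4 %, with 11.2 % of its substrate left.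

The constants were chosen freely; the rest is arithmetic.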